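**Retrosynthetic overview**
1. Ring A is closed last by an intramolecular aldol of the C4 lactone enolate onto a C3 aldehyde; the 2β,3β-diol then comes from the 3-ketone (enolate hydroxylation, bulky hydride).
2. The five-membered ring B comes from a six-membered precursor by photochemical Wolff ring contraction, which extrudes C7 as the carboxyl group.
3. The 19,10-lactone and the C4–C5 bond come from an intramolecular Michael addition of a C10–O propanoate onto a Δ5-7-enone.
4. Ring D and the C11 oxygen come from a 5-exo Heck cyclisation of a 2-bromoallyl group onto the ring C alkene, which ends as a C11 silyl enol ether.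
5. Ring C, fused to the six-membered ring B precursor, comes from a catalytic enantioselective quinone Diels–Alder reaction. Order of ring formation: C (+ six-membered B) → D → lactone → B (contraction) → A.

Assumption 1: locants are gibberellane locants (C7 = ring B carboxyl carbon, C17 = exocyclic CH2, C18 = C4 methyl, C19 = lactone carbonyl), also in the six-membered ring B precursor (C5, C6, C7, C8, C9, C10); β is the face of H5, H9 and the C15–C16 bridge, α the face of the lactone.
Assumption 2: the (R)-configured oxazaborolidinium catalyst is taken to give the enantiomer drawn for 8; if the sense were opposite, its mirror image would be used with no other change.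

Step 1
Reactants: 1 guaiacol (2-methoxyphenol); 2 2,3-dibromopropene
Product: 3 1-[(2-bromoprop-2-en-1-yl)oxy]-2-methoxybenzene
Conditions: K2CO3, acetone, reflux
Reagents that add atoms: none
Why: Williamson ether synthesis; only the allylic bromide of 2 undergoes SN2, the vinylic bromide is inert.

Step 2
Reactants: 3 1-[(2-bromoprop-2-en-1-yl)oxy]-2-methoxybenzene
Product: 4 2-(2-bromoprop-2-en-1-yl)-6-methoxyphenol
Conditions: PhNEt2, 190 °C
Reagents that add atoms: none
Why: aromatic Claisen rearrangement ([3,3]) moves the 2-bromoallyl group to the only free ortho carbon.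

Step 3
Reactants: 4 2-(2-bromoprop-2-en-1-yl)-6-methoxyphenol
Product: 5 2-(2-bromoprop-2-en-1-yl)-6-methoxy-1,4-benzoquinone
Conditions: O2 (1 atm), Co(C16H14N2O2) (salcomine, 10 mol %), DMF, rt
Reagents that add atoms: dioxygen O=O
Why: cobalt–salen-catalysed aerobic para-oxidation of a 2,6-disubstituted phenol to the p-benzoquinone; the para carbon is the only open site.

Step 4
Reactants: 6 (E)-crotonaldehyde
Product: 7 (E)-1-(tert-butyldimethylsilyloxy)buta-1,3-diene
Conditions: TBSOTf, Et3N, Et2O, 0 °C to rt
Reagents that add atoms: tert-butyldimethylsilyl trifluoromethanesulfonate CC(C)(C)[Si](C)(C)OS(=O)(=O)C(F)(F)F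
Why: O-silylation of the enal with γ-deprotonation (silyl dienol ether formation) gives the (E)-1-silyloxydiene.

Step 5
Reactants: 5 2-(2-bromoprop-2-en-1-yl)-6-methoxy-1,4-benzoquinone; 7 (E)-1-(tert-butyldimethylsilyloxy)buta-1,3-diene
Product: 8 cis-fused Diels–Alder adduct (8-(2-bromoallyl), H9 cis to it, 11α-OTBS cis to the C10 carbonyl, 6-OMe, Δ5, Δ12)
Conditions: (R)-o-tolyl oxazaborolidine C24H24BNO activated with HN(SO2CF3)2 (20 mol %), CH2Cl2, −78 °C
Reagents that add atoms: none
Why: catalytic enantioselective quinone Diels–Alder reaction with a chiral oxazaborolidinium Lewis acid; the methoxy group switches off its own double bond and makes the C10 carbonyl the more basic (vinylogous ester) oxygen, so catalyst binding there makes the bromoallyl-bearing C8 the electrophilic β-carbon, which joins the unsubstituted diene terminus; suprafacial endo addition puts H9 cis to the bromoallyl group and the silyloxy group cis to the C10 carbonyl, and the catalyst's face selection fixes C8 and C9 absolutely.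

Step 6
Reactants: 8 cis-fused Diels–Alder adduct
Product: 11 C7 trimethylsilyl enol ether of the saturated 7,10-dione (C10 ketone free), via 6-methoxy-7,10-dione 9 (not isolated), via C7 samarium diiodide enolate 10 (not isolated)
Conditions: SmI2 (2.1 equiv), MeOH (2.0 equiv), THF, −78 °C; then SmI2 (2.2 equiv), −78 °C; then Me3SiCl, −78 to 0 °C; non-aqueous work-up
Reagents that add atoms: chlorotrimethylsilane C[Si](C)(C)Cl
Why: Proposed new method: SmI2 first reduces the ene-dione to its bis-enolate, which methanol C-protonates to the 6-methoxy dione 9, then a second electron pair cleaves the C6–OMe bond α to the C7 ketone and leaves the regiodefined C7 enolate 10 of trivalent samarium, which Me3SiCl traps so that C7 is masked and only the C10 ketone stays free; the closest known reactions are the SmI2 reduction of ene-diones and the SmI2 α-deoxygenation of α-alkoxy ketones with enolate trapping.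

Step 7
Reactants: 11 C7 trimethylsilyl enol ether (C10 ketone free); 12 [2-(1,3-dioxan-2-yl)ethyl]magnesium bromide
Product: 13 10α-hydroxy-10β-[2-(1,3-dioxan-2-yl)ethyl] 7-ketone (8-(2-bromoallyl), 11α-OTBS, Δ12)
Conditions: 12 premixed with CeCl3 (1.5 equiv), THF, −78 °C; then aq. citric acid, 0 °C
Reagents that add atoms: none
Why: organocerium (Imamoto) 1,2-addition to the only free ketone; the reagent enters C10 from the convex face of the cis-fused bicycle (cis to H9, anti to C11 and its silyloxy group), giving the 10α-carbinol, and the acidic work-up returns the C7 enol silane to the ketone.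

Step 8
Reactants: 13 10α-hydroxy-10β-[2-(1,3-dioxan-2-yl)ethyl] 7-ketone
Product: 14 tricyclic Heck product (ring D closed, 16-methylene, C11 TBS enol ether Δ11, 10α-OH, 7-ketone)
Conditions: Pd(OAc)2 (10 mol %), PPh3 (30 mol %), Et3N, MeCN, 80 °C
Reagents that add atoms: none
Why: intramolecular Heck reaction; 5-exo syn-carbopalladation of the C12=C13 alkene by the C16 alkenylpalladium closes ring D (the two-carbon bridge can only form cis, so C13 follows C8), and the only syn β-hydrogen is H11 (β, because the silyloxy group is α), so elimination gives the C11 silyl enol ether and leaves the 16-methylene in place.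

Step 9
Reactants: 14 tricyclic Heck product
Product: 16 10α,11β-diol 7-ketone, via 10α-hydroxy-7,11-dione 15 (not isolated)
Conditions: HF·pyridine, THF, 0 °C; then Me4NBH(OAc)3, MeCN/AcOH, −20 °C
Reagents that add atoms: none
Why: enol silane cleavage followed by Evans–Saksena hydroxyl-directed reduction; the acetoxyborohydride bound to the C10 oxygen delivers hydride to the α-face of the C11 ketone (the β-face is also shielded by the C15–C16 bridge), giving the axial 11β-alcohol, while the isolated C7 ketone is not reduced.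

Step 10
Reactants: 16 10α,11β-diol 7-ketone
Product: 17 11β-OTBS ether (10α-OH free)
Conditions: TBSOTf (1.1 equiv), 2,6-lutidine, CH2Cl2, −78 °C
Reagents that add atoms: tert-butyldimethylsilyl trifluoromethanesulfonate CC(C)(C)[Si](C)(C)OS(=O)(=O)C(F)(F)F
Why: selective silyl ether formation at the secondary alcohol; the tertiary C10 alcohol does not react at −78 °C.

Step 11
Reactants: 17 11β-OTBS ether
Product: 18 Δ5-en-7-one
Conditions: LiN(i-Pr)2 (2.2 equiv), THF, −78 °C; then PhS(Cl)=N-t-Bu, −78 °C
Reagents that add atoms: none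
Why: Mukaiyama dehydrogenation of the ketone lithium enolate with N-tert-butylbenzenesulfinimidoyl chloride; the C7 ketone can enolise only toward C6 because C8 is quaternary, so only the Δ5 enone forms.

Step 12
Reactants: 18 Δ5-en-7-one; 19 propanoyl chloride
Product: 20 10α-O-propanoate of the Δ5-en-7-one
Conditions: KN(SiMe3)2 (1.05 equiv), THF, −78 °C; then 19, −78 to 0 °C
Reagents that add atoms: none
Why: O-acylation of the hindered tertiary potassium alkoxide; the enone has no enolisable hydrogen (C8 and C10 are both quaternary), so the base only deprotonates the alcohol.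

Step 13
Reactants: 20 10α-O-propanoate
Product: 21 19,10-lactone 7-ketone with six-membered ring B (H5 β; C4 epimers)
Conditions: KN(SiMe3)2 (1.1 equiv), THF, −78 to −20 °C; aq. NH4Cl
Reagents that add atoms: none
Why: intramolecular Michael addition (5-exo-trig) of the propanoate enolate to C5; the tether from the α-oxygen on C10 can deliver C4 only to the α-face of C5, so H5 ends β and the lactone is cis-fused.

Step 14
Reactants: 21 19,10-lactone 7-ketone
Product: 23 6-diazo-7-ketone lactone, via 6-trifluoroacetyl ketone 22 (not isolated)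
Conditions: LiN(SiMe3)2, THF, −78 °C; CF3CO2CH2CF3; then MsN3, Et3N, H2O, MeCN, rt
Reagents that add atoms: methanesulfonyl azide CS(=O)(=O)N=[N+]=[N-]; 2,2,2-trifluoroethyl trifluoroacetate O=C(OCC(F)(F)F)C(F)(F)F (its CF3CO group stays only in 22)
Why: Danheiser detrifluoroacetylative diazo transfer; C6 is the only enolisable position of the C7 ketone and is more acidic than the lactone C4–H.

Step 15
Reactants: 23 6-diazo-7-ketone lactone
Product: 25 ring-contracted 2-(trimethylsilyl)ethyl 7-ester (five-membered ring B, natural C6), via ring-contracted ketene 24 (not isolated)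
Conditions: hν (Hg lamp, Pyrex), Me3SiCH2CH2OH (10 equiv), THF, rt; then DBU (0.2 equiv), rt
Reagents that add atoms: 2-(trimethylsilyl)ethanol C[Si](C)(C)CCO
Why: photochemical Wolff rearrangement; C8 migrates to the C6 carbene carbon so that the six-membered ring contracts and C7 becomes the exocyclic ketene, which the alcohol traps, and DBU equilibrates C6 to the more stable ester trans to the C4–C5 bond (the natural configuration).

Step 16
Reactants: 25 ring-contracted 2-(trimethylsilyl)ethyl 7-ester
Product: 26 C3 aldehyde (10β-(3-oxopropyl) lactone ester)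
Conditions: AcOH/H2O/THF (3:1:1), 55 °C
Reagents that add atoms: water O
Why: acid-catalysed acetal hydrolysis; acetic acid is too weak to protonate the 16-methylene or to cleave the hindered axial silyl ether and the silylethyl ester.

Step 17
Reactants: 26 C3 aldehyde
Product: 27 ring-A-closed 3-hydroxy 19,10-lactone (3-epimers)
Conditions: KOt-Bu (0.3 equiv), t-BuOH/THF, 0 °C
Reagents that add atoms: none
Why: intramolecular aldol addition of the C4 lactone enolate to the C3 aldehyde closes ring A; the chain on C10 can reach C4 only on the face cis to C1, which fixes quaternary C4, and the C3 epimer mixture is removed by the next oxidation.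

Step 18
Reactants: 27 ring-A-closed 3-hydroxy lactone
Product: 28 3-ketone
Conditions: Dess–Martin periodinane, NaHCO3, CH2Cl2, rt
Reagents that add atoms: none
Why: Dess–Martin oxidation converts both C3 epimers into the same ketone under non-basic conditions that spare the β-keto lactone.

Step 19
Reactants: 28 3-ketone
Product: 29 2β-hydroxy-3-ketone
Conditions: KN(SiMe3)2 (1.1 equiv), THF, −78 °C; then 3-phenyl-2-(phenylsulfonyl)oxaziridine, −78 °C; aq. NH4Cl
Reagents that add atoms: 3-phenyl-2-(phenylsulfonyl)oxaziridine O=S(=O)(c1ccccc1)N1OC1c1ccccc1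
Why: Davis enolate hydroxylation; the ketone enolises only toward C2 (C4 is quaternary) and the oxidant attacks the β-face opposite the lactone bridge, giving the equatorial 2β-alcohol, which is also the thermodynamic epimer.

Step 20
Reactants: 29 2β-hydroxy-3-ketone
Product: 30 2β,3β-diol (11β-OTBS, silylethyl 7-ester)
Conditions: K[HB(s-Bu)3] (2.5 equiv), THF, −78 °C
Reagents that add atoms: none
Why: bulky trialkylborohydride reduction; the large hydride attacks the 3-ketone equatorially and gives the axial 3β-alcohol, cis to the 2β-hydroxyl, while lactone and ester are untouched at −78 °C.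

Step 21
Reactants: 30 2β,3β-diol (11β-OTBS, silylethyl 7-ester)
Product: 31 target, 2β,3β,11β-trihydroxy 19,10-lactone 7-acid (CNP0322347.1)
Conditions: Bu4NF, AcOH (1:1), THF, 45 °C
Reagents that add atoms: none
Why: fluoride-mediated global desilylation; Si–O cleavage frees the 11β-alcohol and fluoride-induced β-elimination of the 2-(trimethylsilyl)ethyl ester frees the acid without base hydrolysis, so the retro-aldol-prone 3-hydroxy lactone is not epimerised.

**Compound list**
1 | guaiacol (2-methoxyphenol) | COc1ccccc1O | starting material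
2 | 2,3-dibromopropene | C=C(Br)CBr | starting material
3 | 1-[(2-bromoprop-2-en-1-yl)oxy]-2-methoxybenzene | COc1ccccc1OCC(Br)=C | intermediate
4 | 2-(2-bromoprop-2-en-1-yl)-6-methoxyphenol | COc1cccc(CC(Br)=C)c1O | intermediate
5 | 2-(2-bromoprop-2-en-1-yl)-6-methoxy-1,4-benzoquinone | COC1=CC(=O)C=C(CC(Br)=C)C1=O | intermediate
6 | (E)-crotonaldehyde | C/C=C/C=O | starting material
7 | (E)-1-(tert-butyldimethylsilyloxy)buta-1,3-diene | C=C/C=C/O[Si](C)(C)C(C)(C)C | intermediate
8 | cis-fused adduct, 8a-(2-bromoprop-2-en-1-yl)-5-(tert-butyldimethylsilyloxy)-2-methoxy-4a,5,8,8a-tetrahydronaphthalene-1,4-dione (8-bromoallyl cis to H9, 11α-OTBS, 6-OMe) | C=C(Br)C[C@]12CC=C[C@@H](O[Si](C)(C)C(C)(C)C)[C@H]1C(=O)C=C(OC)C2=O | intermediate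
9 | 6-methoxy-7,10-dione (C5 now CH2; C6 epimers) | C=C(Br)C[C@]12CC=C[C@@H](O[Si](C)(C)C(C)(C)C)[C@H]1C(=O)CC(OC)C2=O | intermediate
10 | C7 samarium diiodide enolate (C6=C7–O–SmI2, C10 ketone free) | C=C(Br)C[C@]12CC=C[C@@H](O[Si](C)(C)C(C)(C)C)[C@H]1C(=O)CC=C2O[Sm](I)I | intermediate
11 | C7 trimethylsilyl enol ether of the saturated 7,10-dione (C10 ketone free) | C=C(Br)C[C@]12CC=C[C@@H](O[Si](C)(C)C(C)(C)C)[C@H]1C(=O)CC=C2O[Si](C)(C)C | intermediate
12 | [2-(1,3-dioxan-2-yl)ethyl]magnesium bromide (0.5 M in THF) | Br[Mg]CCC1OCCCO1 | starting material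
13 | 10α-hydroxy-10β-[2-(1,3-dioxan-2-yl)ethyl] 7-ketone (8-(2-bromoallyl), 11α-OTBS, Δ12) | C=C(Br)C[C@]12CC=C[C@@H](O[Si](C)(C)C(C)(C)C)[C@H]1[C@](O)(CCC3OCCCO3)CCC2=O | intermediate
14 | tricyclic Heck product (rings C and D closed, 16-methylene, C11 TBS enol ether, 10α-OH, 7-ketone) | C=C1C[C@]23C[C@H]1C=C(O[Si](C)(C)C(C)(C)C)[C@H]2[C@](O)(CCC4OCCCO4)CCC3=O | intermediate
15 | 10α-hydroxy-7,11-dione | C=C1C[C@]23C[C@H]1CC(=O)[C@H]2[C@](O)(CCC4OCCCO4)CCC3=O | intermediate
16 | 10α,11β-diol 7-ketone | C=C1C[C@]23C[C@H]1C[C@H](O)[C@H]2[C@](O)(CCC4OCCCO4)CCC3=O | intermediate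
17 | 11β-OTBS ether, 10α-OH, 7-ketone | C=C1C[C@]23C[C@H]1C[C@H](O[Si](C)(C)C(C)(C)C)[C@H]2[C@](O)(CCC4OCCCO4)CCC3=O | intermediate
18 | Δ5-en-7-one (11β-OTBS, 10α-OH) | C=C1C[C@]23C[C@H]1C[C@H](O[Si](C)(C)C(C)(C)C)[C@H]2[C@](O)(CCC4OCCCO4)C=CC3=O | intermediate
19 | propanoyl chloride | CCC(=O)Cl | starting material
20 | 10α-O-propanoate of the Δ5-en-7-one | C=C1C[C@]23C[C@H]1C[C@H](O[Si](C)(C)C(C)(C)C)[C@H]2[C@](OC(=O)CC)(CCC4OCCCO4)C=CC3=O | intermediate
21 | 19,10-lactone 7-ketone, six-membered ring B (H5 β; C4 epimers) | C=C1C[C@]23C[C@H]1C[C@H](O[Si](C)(C)C(C)(C)C)[C@H]2[C@@]5(CCC4OCCCO4)OC(=O)C(C)[C@H]5CC3=O | intermediate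
22 | 6-trifluoroacetyl ketone | C=C1C[C@]23C[C@H]1C[C@H](O[Si](C)(C)C(C)(C)C)[C@H]2[C@@]5(CCC4OCCCO4)OC(=O)C(C)[C@H]5C(C(=O)C(F)(F)F)C3=O | intermediate
23 | 6-diazo-7-ketone lactone | C=C1C[C@]23C[C@H]1C[C@H](O[Si](C)(C)C(C)(C)C)[C@H]2[C@@]5(CCC4OCCCO4)OC(=O)C(C)[C@H]5C(=[N+]=[N-])C3=O | intermediate
24 | ring-contracted ketene (C6=C7=O) | C=C1C[C@]23C[C@H]1C[C@H](O[Si](C)(C)C(C)(C)C)[C@H]2[C@@]5(CCC4OCCCO4)OC(=O)C(C)[C@H]5C3=C=O | intermediate
25 | 2-(trimethylsilyl)ethyl 7-ester, five-membered ring B, 19,10-lactone, 10β-[2-(1,3-dioxan-2-yl)ethyl], 11β-OTBS (C4 epimers) | C=C1C[C@]23C[C@H]1C[C@H](O[Si](C)(C)C(C)(C)C)[C@H]2[C@@]5(CCC4OCCCO4)OC(=O)C(C)[C@H]5[C@@H]3C(=O)OCC[Si](C)(C)C | intermediate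
26 | C3 aldehyde (10β-(3-oxopropyl)) | C=C1C[C@]23C[C@H]1C[C@H](O[Si](C)(C)C(C)(C)C)[C@H]2[C@@]5(CCC=O)OC(=O)C(C)[C@H]5[C@@H]3C(=O)OCC[Si](C)(C)C | intermediate
27 | ring-A-closed 3-hydroxy 19,10-lactone (3-epimers), 11β-OTBS, silylethyl 7-ester | C=C1C[C@]23C[C@H]1C[C@H](O[Si](C)(C)C(C)(C)C)[C@H]2[C@@]12CCC(O)[C@@](C)(C(=O)O1)[C@H]2[C@@H]3C(=O)OCC[Si](C)(C)C | intermediate
28 | 3-ketone | C=C1C[C@]23C[C@H]1C[C@H](O[Si](C)(C)C(C)(C)C)[C@H]2[C@@]12CCC(=O)[C@@](C)(C(=O)O1)[C@H]2[C@@H]3C(=O)OCC[Si](C)(C)C | intermediate
29 | 2β-hydroxy-3-ketone | C=C1C[C@]23C[C@H]1C[C@H](O[Si](C)(C)C(C)(C)C)[C@H]2[C@@]12C[C@H](O)C(=O)[C@@](C)(C(=O)O1)[C@H]2[C@@H]3C(=O)OCC[Si](C)(C)C | intermediate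
30 | 2β,3β-diol, 11β-OTBS, silylethyl 7-ester | C=C1C[C@]23C[C@H]1C[C@H](O[Si](C)(C)C(C)(C)C)[C@H]2[C@@]12C[C@H](O)[C@H](O)[C@@](C)(C(=O)O1)[C@H]2[C@@H]3C(=O)OCC[Si](C)(C)C | intermediate
31 | target CNP0322347.1 (2β,3β,11β-trihydroxy 19,10-lactone 7-acid with 16-methylene) | C=C1C[C@]23C[C@H]1C[C@H](O)[C@H]2[C@@]12C[C@H](O)[C@H](O)[C@@](C)(C(=O)O1)[C@H]2[C@@H]3C(=O)O | target

**Totals**
Total step count: 21. Longest linear sequence: 20 steps (steps 1–3 and 5–21 from guaiacol); step 4 is a one-step branch.

**Three steps most likely to fail**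

Step 5 (the enantioselective quinone Diels–Alder reaction). The strongly acidic catalyst may destroy the silyloxydiene or give low selectivity. The fallback sets out from 5 and 7 and replaces asymmetric catalysis by resolution. BF3·OEt2 in CH2Cl2 at −78 °C also binds the C10 carbonyl and should give the same regio- and endo-selectivity, but as a racemate. Preparative chromatography on a chiral stationary phase then separates 8 from the mirror-image adduct F1, which is discarded. The route is rejoined at 8.

Step 6 (the one-pot SmI2 sequence). Loss of methoxide from an intermediate enolate, or over-reduction, could scramble the regiodefined C7 enolate. The fallback sets out from 8 and gives up enolate masking in favour of steric differentiation. Excess SmI2 with MeOH in THF at −78 °C reduces 8 fully to the saturated 7,10-dione F2. The organocerium reagent from 12 and CeCl3 is then added at −78 °C and should prefer the C10 ketone, because C7 sits next to the quaternary C8. The route is rejoined at 13.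

Step 7 (facial selectivity at C10). If the organocerium reagent enters from the α-face, the wrong C10 epimer forms. The fallback sets out from 11 and installs the two C10 substituents in the opposite order, carbon first and oxygen second. Wittig olefination of the C10 ketone with the ylide from [2-(1,3-dioxan-2-yl)ethyl]triphenylphosphonium bromide and KN(SiMe3)2, followed by acidic work-up, gives the C10 alkylidene 7-ketone F3. Epoxidation with mCPBA and NaHCO3 at 0 °C is selective for this trisubstituted alkene and uses the same accessible α-face, giving the 10α,1-epoxide F4. LiEt3BH opens the epoxide at the less substituted C1 and also reduces the C7 ketone, giving the 7,10α-diol F5. Dess–Martin oxidation of the secondary C7 alcohol rejoins the route at 13.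

**Further compounds**
F1 | step 5 | mirror-image Diels–Alder adduct (enantiomer of 8) | C=C(Br)C[C@@]12CC=C[C@H](O[Si](C)(C)C(C)(C)C)[C@@H]1C(=O)C=C(OC)C2=O
F2 | step 6 | saturated 7,10-dione (C5 and C6 both CH2) | C=C(Br)C[C@]12CC=C[C@@H](O[Si](C)(C)C(C)(C)C)[C@H]1C(=O)CCC2=O
F3 | step 7 | C10 alkylidene 7-ketone (C10=C1H–CH2–dioxanyl) | C=C(Br)C[C@]12CC=C[C@@H](O[Si](C)(C)C(C)(C)C)[C@H]1C(=CCC3OCCCO3)CCC2=O
F4 | step 7 | 10α,1-epoxide 7-ketone | C=C(Br)C[C@]12CC=C[C@@H](O[Si](C)(C)C(C)(C)C)[C@H]1[C@@]3(OC3CC4OCCCO4)CCC2=O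
F5 | step 7 | 7,10α-diol (10β-[2-(1,3-dioxan-2-yl)ethyl]) | C=C(Br)C[C@]12CC=C[C@@H](O[Si](C)(C)C(C)(C)C)[C@H]1[C@](O)(CCC3OCCCO3)CCC2O
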